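**Retrosynthetic overview**

1. Lepadin H ⇐ C3–O acyl bond by Mitsunobu esterification (inversion at C3) of the 2,3-cis alcohol 26 with (2E,4E)-octa-2,4-dienoic acid 29, then loss of N-Boc and O-TBS.
2. 26 ⇐ C5–C1' bond by B-alkyl Suzuki coupling of the C5 enol triflate 19 with the 9-BBN adduct of alkene 23 (from (R)-2-propyloxirane, which supplies C5'), then hydrogenation of C5=C6 and O-debenzylation.
3. 19 ⇐ cis-fused ketone 18 ⇐ dihydropyridine 13 by hydrogenation of C3=C4 (sets C3), acid removal of the N-auxiliary, and hydrogenation of C4a=C8a (sets the ring fusion).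
4. 13 ⇐ vinylogous amide 3 + enal 10. The route rests on this feature: N1–C8a=C4a–C5(=O) is the vinylogous amide of cyclohexane-1,3-dione and C2(Me)–C3(O)–C4 is a 2-alkoxybut-2-enal, so the piperidine ring is stitched on by C4a–C4 condensation and N1–C2 6π-azaelectrocyclization.
5. Ring order: the carbocycle (C4a–C8a) comes with the dione; the piperidine ring is closed in the key step. The auxiliary carries a 4-methoxy group (spectator change) so that acid can remove it before the ring-fusion hydrogenation.

Key step: step 6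

The enantiomer of the auxiliary is chosen to favour the (2S) epimer of 13 under equilibrating conditions; this choice changes nothing else, because the auxiliary is removed in step 8.

**Route**

Step 1
Reactants: 1 cyclohexane-1,3-dione; 2 1-(4-methoxyphenyl)ethan-1-amine (the enantiomer that leads to the 2S series in step 6)
Product: 3 3-{[1-(4-methoxyphenyl)ethyl]amino}cyclohex-2-en-1-one
Conditions: toluene, cat. AcOH, Dean–Stark, reflux
Reagents that add atoms: none
Why: Condensation of a primary amine with a cyclic 1,3-dione gives the vinylogous amide (enaminone) once water is removed, and the benzylic stereocentre is not involved.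

Step 2
Reactants: 4 methyl 2-(benzyloxy)acetate; 5 acetaldehyde
Product: 6 methyl 2-(benzyloxy)-3-hydroxybutanoate (racemic, syn/anti mixture)
Conditions: LDA, THF, −78 °C; then 5; aq. NH4Cl
Reagents that add atoms: none
Why: Aldol addition of a glycolate ester lithium enolate fixes the donor and acceptor roles that a direct cross-aldol of two aldehydes would leave open, and both new stereocentres are erased in step 3.

Step 3
Reactants: 6 methyl 2-(benzyloxy)-3-hydroxybutanoate
Product: 8 methyl (Z)-2-(benzyloxy)but-2-enoate, via mesylate 7 (not isolated)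
Conditions: MsCl, Et3N, CH2Cl2, 0 °C; then DBU, rt
Reagents that add atoms: none
Why: Mesylation and E1cB elimination (aldol dehydration) should give mainly the thermodynamically preferred (Z)-2-alkoxy enoate, with the methyl trans to the ester.

Step 4
Reactants: 8 methyl (Z)-2-(benzyloxy)but-2-enoate
Product: 9 (Z)-2-(benzyloxy)but-2-en-1-ol
Conditions: DIBAL-H (2.2 equiv), CH2Cl2, −78 °C; Rochelle salt
Reagents that add atoms: none
Why: DIBAL-H 1,2-reduction of a conjugated ester gives the allylic alcohol, and the neutral tartrate work-up spares the acid-labile enol ether.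

Step 5
Reactants: 9 (Z)-2-(benzyloxy)but-2-en-1-ol
Product: 10 (Z)-2-(benzyloxy)but-2-enal
Conditions: MnO2, CH2Cl2, rt
Reagents that add atoms: none
Why: MnO2 oxidation of an allylic alcohol gives the enal under neutral conditions without touching the enol ether or the alkene geometry.

Step 6
Reactants: 3 3-{[1-(4-methoxyphenyl)ethyl]amino}cyclohex-2-en-1-one; 10 (Z)-2-(benzyloxy)but-2-enal
Product: 13 (2S)-3-(benzyloxy)-1-[1-(4-methoxyphenyl)ethyl]-2-methyl-1,2,7,8-tetrahydroquinolin-5(6H)-one, via iminium acetate 11 (not isolated), via 1-azatriene 12 (not isolated)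
Conditions: 10, piperidinium acetate (1 equiv), Na2SO4, EtOAc, 85 °C; then 3, toluene, 110 °C, sealed tube
Reagents that add atoms: none
Why: This is the aza-[3+3] annulation of a vinylogous amide with an α,β-unsaturated iminium salt, a known condensation/electrocyclization sequence applied here to a 2-alkoxy enal: the enaminone α-carbon of 3 (future C4a) adds 1,2 to the iminium carbon of 11 (future C4) and loss of piperidine gives the 1-azatriene 12 (N1=C8a–C4a=C4–C3=C2). Thermal disrotatory 6π-azaelectrocyclization of 12 then forms N1–C2 and closes the only new ring, the six-membered dihydropyridine, onto the existing carbocycle. C2 is the only new stereocentre and is controlled by the N-(1-arylethyl) auxiliary, which through allylic 1,3-strain holds the C2 methyl pseudoaxial and biases the sense of rotation (torquoselectivity); because the closure is reversible at this temperature, the C2 epimers can equilibrate toward the less strained one. The step needs C- over N-attack and 1,2- over 1,4-addition; both follow from the soft carbon nucleophilicity of the enaminone and from the donor benzyloxy group, which lowers the electrophilicity of the enal β-carbon further. Na2SO4 takes up the water of condensation, and the benzyloxy group is carried through as the C3 enol ether.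

Step 7
Reactants: 13 (2S)-3-(benzyloxy)-1-[1-(4-methoxyphenyl)ethyl]-2-methyl-1,2,7,8-tetrahydroquinolin-5(6H)-one
Product: 14 (2S,3S)-3-(benzyloxy)-1-[1-(4-methoxyphenyl)ethyl]-2-methyl-2,3,4,6,7,8-hexahydroquinolin-5(1H)-one
Conditions: H2 (3 bar), 5% Pt/C, K2CO3 (solid), EtOAc, rt
Reagents that add atoms: none
Why: Heterogeneous hydrogenation over Pt (which does not cleave the benzylic C–O and C–N bonds) should saturate only the C3=C4 enol ether, the push-pull C4a=C8a being inert in neutral medium, and H2 should add anti to the pseudoaxial C2 methyl so that the C3 benzyloxy group ends cis to it (3S).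

Step 8
Reactants: 14 (2S,3S)-3-(benzyloxy)-1-[1-(4-methoxyphenyl)ethyl]-2-methyl-2,3,4,6,7,8-hexahydroquinolin-5(1H)-one
Product: 15 (2S,3S)-3-(benzyloxy)-2-methyl-2,3,4,6,7,8-hexahydroquinolin-5(1H)-one
Conditions: TFA/CH2Cl2 (1:1), anisole, 25 → 50 °C
Reagents that add atoms: none
Why: Acidolytic N-debenzylation (SN1) releases the stabilised 4-methoxy-α-methylbenzyl cation from the amide-like vinylogous amide nitrogen, anisole traps it by Friedel–Crafts alkylation, and the alkyl benzyl ether and both stereocentres should be untouched.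

Step 9
Reactants: 15 (2S,3S)-3-(benzyloxy)-2-methyl-2,3,4,6,7,8-hexahydroquinolin-5(1H)-one
Product: 17 tert-butyl (2S,3S,4aR,8aR)-3-(benzyloxy)-5-hydroxy-2-methyloctahydroquinoline-1(2H)-carboxylate (C5 epimers), via amino alcohol 16 (not isolated)
Conditions: H2 (40 bar), 5% Pt/C, AcOH, rt; filter, evaporate; then Boc2O, Et3N, CH2Cl2, 40 °C
Reagents that add atoms: di-tert-butyl dicarbonate, CC(C)(C)OC(=O)OC(=O)OC(C)(C)C
Why: Catalytic hydrogenation of a secondary cyclic enaminone in acetic acid (via its protonated vinylogous iminium form) followed by carbamate formation should add H2 syn across C4a=C8a on the face opposite the cis C2-methyl and C3-benzyloxy groups, one of which is pseudoaxial in either half-chair, giving the cis ring fusion with H-4a and H-8a cis to H-2; the C5 carbonyl is expected to be reduced as well (corrected in step 10), and immediate N-Boc protection guards against retro-aza-Michael epimerization.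

Step 10
Reactants: 17 tert-butyl (2S,3S,4aR,8aR)-3-(benzyloxy)-5-hydroxy-2-methyloctahydroquinoline-1(2H)-carboxylate
Product: 18 tert-butyl (2S,3S,4aR,8aR)-3-(benzyloxy)-2-methyl-5-oxooctahydroquinoline-1(2H)-carboxylate
Conditions: Dess–Martin periodinane, NaHCO3, CH2Cl2, rt
Reagents that add atoms: none
Why: Dess–Martin oxidation under buffered, near-neutral conditions converges both carbinol epimers on the ketone without enolising C4a, and the carbamate nitrogen is too poor a leaving group for β-elimination.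

Step 11
Reactants: 18 tert-butyl (2S,3S,4aR,8aR)-3-(benzyloxy)-2-methyl-5-oxooctahydroquinoline-1(2H)-carboxylate
Product: 19 tert-butyl (2S,3S,4aR,8aR)-3-(benzyloxy)-2-methyl-5-(trifluoromethanesulfonyloxy)-3,4,4a,7,8,8a-hexahydroquinoline-1(2H)-carboxylate
Conditions: KHMDS, THF, −78 °C; then PhNTf2, −78 → 0 °C
Reagents that add atoms: N-phenylbis(trifluoromethanesulfonimide), O=S(=O)(N(c1ccccc1)S(=O)(=O)C(F)(F)F)C(F)(F)F
Why: Kinetic deprotonation removes a proton from the C6 methylene and not from the hindered ring-fusion methine C4a (so C4a is neither epimerised nor set up for β-elimination), and O-triflation of the enolate gives the C5=C6 enol triflate.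

Step 12
Reactants: 20 (R)-2-propyloxirane; 21 allylmagnesium bromide
Product: 22 (R)-oct-7-en-4-ol
Conditions: CuI (10 mol%), THF, −30 → 0 °C; aq. NH4Cl
Reagents that add atoms: none
Why: Copper-catalysed Grignard opening of a terminal epoxide occurs by SN2 at the unsubstituted carbon, so the stereocentre is not touched and the (R) configuration (future C5') is carried over.

Step 13
Reactants: 22 (R)-oct-7-en-4-ol
Product: 23 (R)-tert-butyldimethyl(oct-7-en-4-yloxy)silane
Conditions: TBSCl, imidazole, DMF, rt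
Reagents that add atoms: tert-butyldimethylsilyl chloride, CC(C)(C)[Si](C)(C)Cl
Why: Silylation of the secondary alcohol gives an ether that survives hydroboration, aqueous base, hydrogenation in EtOAc and the Mitsunobu step, and that falls with the Boc group at the end.

Step 14
Reactants: 23 (R)-tert-butyldimethyl(oct-7-en-4-yloxy)silane; 19 tert-butyl (2S,3S,4aR,8aR)-3-(benzyloxy)-2-methyl-5-(trifluoromethanesulfonyloxy)-3,4,4a,7,8,8a-hexahydroquinoline-1(2H)-carboxylate
Product: 25 tert-butyl (2S,3S,4aS,8aR)-3-(benzyloxy)-5-[(5R)-5-{[tert-butyl(dimethyl)silyl]oxy}octyl]-2-methyl-3,4,4a,7,8,8a-hexahydroquinoline-1(2H)-carboxylate, via B-alkyl-9-BBN 24 (not isolated)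
Conditions: 23, 9-BBN, THF, 0 °C → rt; then 19, PdCl2(dppf) (5 mol%), AsPh3, Cs2CO3, DMF/H2O, rt → 50 °C
Reagents that add atoms: none
Why: Anti-Markovnikov hydroboration of the terminal alkene followed by B-alkyl Suzuki–Miyaura coupling with the enol triflate forms the C5–C1' bond under mild base that Boc, benzyl ether and TBS ether tolerate.

Step 15
Reactants: 25 tert-butyl (2S,3S,4aS,8aR)-3-(benzyloxy)-5-[(5R)-5-{[tert-butyl(dimethyl)silyl]oxy}octyl]-2-methyl-3,4,4a,7,8,8a-hexahydroquinoline-1(2H)-carboxylate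
Product: 26 tert-butyl (2S,3S,4aS,5S,8aR)-5-[(5R)-5-{[tert-butyl(dimethyl)silyl]oxy}octyl]-3-hydroxy-2-methyloctahydroquinoline-1(2H)-carboxylate
Conditions: H2 (3 bar), Pd(OH)2/C, EtOAc/EtOH (4:1), rt
Reagents that add atoms: none
Why: Heterogeneous hydrogenation with concurrent benzyl ether hydrogenolysis should deliver H2 to C5=C6 from the convex face of the cis-fused bicycle (the face of H-4a and H-8a, opposite the C4 methylene that sits pseudoaxial on allylic C4a), setting C5 with H-5 cis to H-4a and freeing the C3 alcohol.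

Step 16
Reactants: 27 (E)-hex-2-enal; 28 malonic acid
Product: 29 (2E,4E)-octa-2,4-dienoic acid
Conditions: pyridine, piperidine (cat.), 90 °C; aq. HCl
Reagents that add atoms: none
Why: Doebner modification of the Knoevenagel condensation gives the (E)-2-alkenoic acid by decarboxylation of the alkylidene malonic acid and keeps the existing (E) alkene.

Step 17
Reactants: 26 tert-butyl (2S,3S,4aS,5S,8aR)-5-[(5R)-5-{[tert-butyl(dimethyl)silyl]oxy}octyl]-3-hydroxy-2-methyloctahydroquinoline-1(2H)-carboxylate; 29 (2E,4E)-octa-2,4-dienoic acid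
Product: 30 tert-butyl (2S,3R,4aS,5S,8aR)-5-[(5R)-5-{[tert-butyl(dimethyl)silyl]oxy}octyl]-2-methyl-3-{[(2E,4E)-octa-2,4-dienoyl]oxy}octahydroquinoline-1(2H)-carboxylate
Conditions: PPh3, DIAD, toluene, 0 °C → rt
Reagents that add atoms: none
Why: In the Mitsunobu esterification the carboxylate displaces the alkoxyphosphonium group by SN2 with inversion (3S → 3R, oxygen now trans to the C2 methyl), and the equatorial leaving group has no antiperiplanar hydrogen, which disfavours elimination.

Step 18
Reactants: 30 tert-butyl (2S,3R,4aS,5S,8aR)-5-[(5R)-5-{[tert-butyl(dimethyl)silyl]oxy}octyl]-2-methyl-3-{[(2E,4E)-octa-2,4-dienoyl]oxy}octahydroquinoline-1(2H)-carboxylate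
Product: 31 lepadin H, (2S,3R,4aS,5S,8aR)-5-[(5R)-5-hydroxyoctyl]-2-methyldecahydroquinolin-3-yl (2E,4E)-octa-2,4-dienoate
Conditions: TFA/H2O (9:1), 0 °C → rt; then aq. NaHCO3/MeOH
Reagents that add atoms: none
Why: Acidolysis removes the Boc carbamate and the secondary TBS ether in one operation, and the dienoate ester and all stereocentres are stable to acid, the ester oxygen being anti to N1 so that O→N acyl shift is not expected.

**Compound list**

1 | cyclohexane-1,3-dione | O=C1CCCC(=O)C1 | starting material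
2 | 1-(4-methoxyphenyl)ethan-1-amine (one enantiomer; configuration of the auxiliary not encoded in the SMILES of 2, 3 and 12–14) | CC(N)c1ccc(OC)cc1 | starting material
3 | 3-{[1-(4-methoxyphenyl)ethyl]amino}cyclohex-2-en-1-one | CC(NC1=CC(=O)CCC1)c1ccc(OC)cc1 | intermediate
4 | methyl 2-(benzyloxy)acetate | COC(=O)COCc1ccccc1 | starting material
5 | acetaldehyde | CC=O | starting material
6 | methyl 2-(benzyloxy)-3-hydroxybutanoate (racemic, syn/anti mixture) | COC(=O)C(OCc1ccccc1)C(C)O | intermediate
7 | methyl 2-(benzyloxy)-3-(methanesulfonyloxy)butanoate (not isolated) | COC(=O)C(OCc1ccccc1)C(C)OS(C)(=O)=O | intermediate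
8 | methyl (Z)-2-(benzyloxy)but-2-enoate | C/C=C(\OCc1ccccc1)C(=O)OC | intermediate
9 | (Z)-2-(benzyloxy)but-2-en-1-ol | C/C=C(\OCc1ccccc1)CO | intermediate
10 | (Z)-2-(benzyloxy)but-2-enal | C/C=C(\OCc1ccccc1)C=O | intermediate
11 | 1-[(2Z)-2-(benzyloxy)but-2-en-1-ylidene]piperidin-1-ium acetate (not isolated) | C/C=C(\OCc1ccccc1)/C=[N+]1CCCCC1.CC(=O)[O-] | intermediate
12 | 1-azatriene, 2-[(2Z)-2-(benzyloxy)but-2-en-1-ylidene]-3-{[1-(4-methoxyphenyl)ethyl]imino}cyclohexan-1-one, butenylidene arm cis to C=N (not isolated) | O=C1CCCC(=NC(C)c2ccc(OC)cc2)/C1=C\C(OCc1ccccc1)=C\C | intermediate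
13 | (2S)-3-(benzyloxy)-1-[1-(4-methoxyphenyl)ethyl]-2-methyl-1,2,7,8-tetrahydroquinolin-5(6H)-one | C[C@H]1C(OCc2ccccc2)=CC3=C(CCCC3=O)N1C(C)c4ccc(OC)cc4 | intermediate
14 | (2S,3S)-3-(benzyloxy)-1-[1-(4-methoxyphenyl)ethyl]-2-methyl-2,3,4,6,7,8-hexahydroquinolin-5(1H)-one | C(c1ccccc1)O[C@H]2CC3=C(CCCC3=O)N(C(C)c4ccc(OC)cc4)[C@H]2C | intermediate
15 | (2S,3S)-3-(benzyloxy)-2-methyl-2,3,4,6,7,8-hexahydroquinolin-5(1H)-one | C(c1ccccc1)O[C@H]2CC3=C(CCCC3=O)N[C@H]2C | intermediate
16 | (2S,3S,4aR,8aR)-3-(benzyloxy)-2-methyldecahydroquinolin-5-ol, C5 epimers, cis-fused, H-2/H-3/H-4a/H-8a all cis (not isolated) | C(c1ccccc1)O[C@H]2C[C@H]3C(O)CCC[C@H]3N[C@H]2C | intermediate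
17 | tert-butyl (2S,3S,4aR,8aR)-3-(benzyloxy)-5-hydroxy-2-methyloctahydroquinoline-1(2H)-carboxylate, C5 epimers | C(c1ccccc1)O[C@H]2C[C@H]3C(O)CCC[C@H]3N(C(=O)OC(C)(C)C)[C@H]2C | intermediate
18 | tert-butyl (2S,3S,4aR,8aR)-3-(benzyloxy)-2-methyl-5-oxooctahydroquinoline-1(2H)-carboxylate | C(c1ccccc1)O[C@H]2C[C@H]3C(=O)CCC[C@H]3N(C(=O)OC(C)(C)C)[C@H]2C | intermediate
19 | tert-butyl (2S,3S,4aR,8aR)-3-(benzyloxy)-2-methyl-5-(trifluoromethanesulfonyloxy)-3,4,4a,7,8,8a-hexahydroquinoline-1(2H)-carboxylate | C(c1ccccc1)O[C@H]2C[C@H]3C(OS(=O)(=O)C(F)(F)F)=CCC[C@H]3N(C(=O)OC(C)(C)C)[C@H]2C | intermediate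
20 | (R)-2-propyloxirane | CCC[C@@H]1CO1 | starting material
21 | allylmagnesium bromide | C=CC[Mg]Br | starting material
22 | (R)-oct-7-en-4-ol | C=CCC[C@H](O)CCC | intermediate
23 | (R)-tert-butyldimethyl(oct-7-en-4-yloxy)silane | C=CCC[C@H](O[Si](C)(C)C(C)(C)C)CCC | intermediate
24 | 9-[(5R)-5-{[tert-butyl(dimethyl)silyl]oxy}octyl]-9-borabicyclo[3.3.1]nonane (not isolated) | C(CCC[C@H](O[Si](C)(C)C(C)(C)C)CCC)B1C2CCCC1CCC2 | intermediate
25 | tert-butyl (2S,3S,4aS,8aR)-3-(benzyloxy)-5-[(5R)-5-{[tert-butyl(dimethyl)silyl]oxy}octyl]-2-methyl-3,4,4a,7,8,8a-hexahydroquinoline-1(2H)-carboxylate | C(c1ccccc1)O[C@H]2C[C@H]3C(CCCC[C@H](O[Si](C)(C)C(C)(C)C)CCC)=CCC[C@H]3N(C(=O)OC(C)(C)C)[C@H]2C | intermediate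
26 | tert-butyl (2S,3S,4aS,5S,8aR)-5-[(5R)-5-{[tert-butyl(dimethyl)silyl]oxy}octyl]-3-hydroxy-2-methyloctahydroquinoline-1(2H)-carboxylate | O[C@H]1C[C@H]2[C@@H](CCCC[C@H](O[Si](C)(C)C(C)(C)C)CCC)CCC[C@H]2N(C(=O)OC(C)(C)C)[C@H]1C | intermediate
27 | (E)-hex-2-enal | CCC/C=C/C=O | starting material
28 | malonic acid | OC(=O)CC(=O)O | starting material
29 | (2E,4E)-octa-2,4-dienoic acid | CCC/C=C/C=C/C(=O)O | intermediate
30 | tert-butyl (2S,3R,4aS,5S,8aR)-5-[(5R)-5-{[tert-butyl(dimethyl)silyl]oxy}octyl]-2-methyl-3-{[(2E,4E)-octa-2,4-dienoyl]oxy}octahydroquinoline-1(2H)-carboxylate | CCC/C=C/C=C/C(=O)O[C@@H]1C[C@H]2[C@@H](CCCC[C@H](O[Si](C)(C)C(C)(C)C)CCC)CCC[C@H]2N(C(=O)OC(C)(C)C)[C@H]1C | intermediate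
31 | lepadin H, (2S,3R,4aS,5S,8aR)-5-[(5R)-5-hydroxyoctyl]-2-methyldecahydroquinolin-3-yl (2E,4E)-octa-2,4-dienoate | CCC/C=C/C=C/C(=O)O[C@@H]1C[C@H]2[C@@H](CCCC[C@H](O)CCC)CCC[C@H]2N[C@H]1C | target

**Step count and risks**

Total step count: 18. Longest linear sequence: 14 steps (2 → 3 → 4 → 5 → 6 → 7 → 8 → 9 → 10 → 11 → 14 → 15 → 17 → 18).

The three steps most likely to fail:

Step 6. The donor-substituted iminium ion may condense so slowly that the enal polymerises or the sequence stalls before ring closure, or the electrocyclization may show too little facial preference at C2 for the epimers of 13 to be obtained pure. The fallback builds C2 and C3 before the piperidine is closed; it sets out from cyclohexane-1,3-dione 1 and comes back at 15. Sharpless asymmetric aminohydroxylation of commercial ethyl (E)-but-2-enoate (tert-butyl carbamate, t-BuOCl, NaOH, K2OsO2(OH)4, the DHQ-type PHAL ligand chosen for the (2R,3S) series) should give ethyl (2R,3S)-3-[(tert-butoxycarbonyl)amino]-2-hydroxybutanoate F1. O-Benzylation with BnBr and Ag2O gives ethyl (2R,3S)-2-(benzyloxy)-3-[(tert-butoxycarbonyl)amino]butanoate F2, and DIBAL-H at −78 °C gives tert-butyl N-[(2S,3R)-3-(benzyloxy)-4-oxobutan-2-yl]carbamate F3. Organocatalytic reductive alkylation of 1 with F3 (Hantzsch ester, cat. L-proline; Knoevenagel condensation then transfer hydrogenation) gives 2-[(2S,3S)-2-(benzyloxy)-3-[(tert-butoxycarbonyl)amino]butyl]cyclohexane-1,3-dione F4. TFA then removes the Boc group and the free amine condenses with a ring carbonyl, closing the piperidine as enaminone 15.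

Step 9. Hydrogen may be delivered to the wrong face of C4a=C8a, or the reduction may run stepwise through the iminium ion with unselective protonation at C4a and give trans-fused material; prolonged exposure to Pt in AcOH may also saturate the benzyl ring. The fallback replaces control in the N–H series by allylic 1,3-strain control in an N-acyl series; it sets out from 15 and comes back at 18. N-Acylation of 15 (NaH, Boc2O, THF) gives tert-butyl (2S,3S)-3-(benzyloxy)-2-methyl-5-oxo-3,4,5,6,7,8-hexahydroquinoline-1(2H)-carboxylate F5, in which the carbamate forces the C2 methyl axial. Neutral hydrogenation over Pt/C in EtOAc should then add H2 anti to that methyl, leave the ketone and the benzyl ether in place, and give 18 directly.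

Step 15. Hydrogen delivery to the trisubstituted C5=C6 alkene of the conformationally mobile N-Boc bicycle may show poor facial selectivity and give C5 epimers. The fallback sets C5 under thermodynamic control; it sets out from ketone 18 and comes back at 26. Wittig methoxymethylenation (Ph3P=CHOMe from the phosphonium chloride and KOt-Bu) gives tert-butyl (2S,3S,4aS,8aR)-3-(benzyloxy)-5-(methoxymethylidene)-2-methyloctahydroquinoline-1(2H)-carboxylate F6. Mild aqueous acid hydrolysis and equilibration with K2CO3 in MeOH give tert-butyl (2S,3S,4aS,5S,8aR)-3-(benzyloxy)-5-formyl-2-methyloctahydroquinoline-1(2H)-carboxylate F7, whose formyl group should settle in the equatorial position on the carbocycle. Methylenation (Ph3P=CH2) gives tert-butyl (2S,3S,4aS,5R,8aR)-3-(benzyloxy)-5-ethenyl-2-methyloctahydroquinoline-1(2H)-carboxylate F8. Cross-metathesis with alkene 23 (second-generation Grubbs catalyst) gives tert-butyl (2S,3S,4aS,5R,8aR)-3-(benzyloxy)-5-[(1E,5R)-5-{[tert-butyl(dimethyl)silyl]oxy}oct-1-en-1-yl]-2-methyloctahydroquinoline-1(2H)-carboxylate F9. Hydrogenation over Pd(OH)2/C then saturates the side-chain alkene, which creates no ring stereocentre, and removes the benzyl group to give 26.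

**Further compounds**

F1 | step 6 | ethyl (2R,3S)-3-[(tert-butoxycarbonyl)amino]-2-hydroxybutanoate | CCOC(=O)[C@H](O)[C@H](C)NC(=O)OC(C)(C)C
F2 | step 6 | ethyl (2R,3S)-2-(benzyloxy)-3-[(tert-butoxycarbonyl)amino]butanoate | CCOC(=O)[C@H](OCc1ccccc1)[C@H](C)NC(=O)OC(C)(C)C
F3 | step 6 | tert-butyl N-[(2S,3R)-3-(benzyloxy)-4-oxobutan-2-yl]carbamate | O=C[C@H](OCc1ccccc1)[C@H](C)NC(=O)OC(C)(C)C
F4 | step 6 | 2-[(2S,3S)-2-(benzyloxy)-3-[(tert-butoxycarbonyl)amino]butyl]cyclohexane-1,3-dione | O=C1CCCC(=O)C1C[C@H](OCc2ccccc2)[C@H](C)NC(=O)OC(C)(C)C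
F5 | step 9 | tert-butyl (2S,3S)-3-(benzyloxy)-2-methyl-5-oxo-3,4,5,6,7,8-hexahydroquinoline-1(2H)-carboxylate | C(c1ccccc1)O[C@H]2CC3=C(CCCC3=O)N(C(=O)OC(C)(C)C)[C@H]2C
F6 | step 15 | tert-butyl (2S,3S,4aS,8aR)-3-(benzyloxy)-5-(methoxymethylidene)-2-methyloctahydroquinoline-1(2H)-carboxylate (E/Z mixture) | C(c1ccccc1)O[C@H]2C[C@H]3C(=COC)CCC[C@H]3N(C(=O)OC(C)(C)C)[C@H]2C
F7 | step 15 | tert-butyl (2S,3S,4aS,5S,8aR)-3-(benzyloxy)-5-formyl-2-methyloctahydroquinoline-1(2H)-carboxylate | C(c1ccccc1)O[C@H]2C[C@H]3[C@@H](C=O)CCC[C@H]3N(C(=O)OC(C)(C)C)[C@H]2C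
F8 | step 15 | tert-butyl (2S,3S,4aS,5R,8aR)-3-(benzyloxy)-5-ethenyl-2-methyloctahydroquinoline-1(2H)-carboxylate | C(c1ccccc1)O[C@H]2C[C@H]3[C@@H](C=C)CCC[C@H]3N(C(=O)OC(C)(C)C)[C@H]2C
F9 | step 15 | tert-butyl (2S,3S,4aS,5R,8aR)-3-(benzyloxy)-5-[(1E,5R)-5-{[tert-butyl(dimethyl)silyl]oxy}oct-1-en-1-yl]-2-methyloctahydroquinoline-1(2H)-carboxylate | C(c1ccccc1)O[C@H]2C[C@H]3[C@@H](/C=C/CC[C@H](O[Si](C)(C)C(C)(C)C)CCC)CCC[C@H]3N(C(=O)OC(C)(C)C)[C@H]2C
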